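**Conventions.** "Top", "middle" and "bottom" denote the epicatechin unit, the central catechin unit and the acylated catechin unit; flavan numbering (O1, C2, C3, C4, C4a, C5–C8, C8a; rings A, B, C) is used for each. TBS = tert-butyldimethylsilyl, TES = triethylsilyl, Bn = benzyl. Compound numbers are those of the steps below.

## The problem

The target is a B-type procyanidin trimer, epicatechin-(4β→8)-catechin-(4α→8)-catechin, whose bottom unit carries at O3 the ester of (S)-1-hydroxy-6-oxocyclohex-2-ene-1-carboxylic acid. Three flavan units must be joined through two C4–C8 bonds without 4→6 isomers or chain growth, and one of fifteen flavan hydroxyl groups must be acylated. Of the nine stereocentres, six (C2 and C3 of each unit) come with (+)-catechin and (−)-epicatechin. C4 of the top unit is controlled by its own C2 and C3 substituents, which lie on one face and steer a nucleophile to the β face. C4 of the 2,3-trans middle unit gets much weaker guidance from C3, and the quaternary carbinol of the acyl ring has no stereogenic neighbour and needs reagent control. The interflavan bonds are acid-labile and the free polyphenol is easily oxidised. The acyl group is the most fragile part: as an α-hydroxy-β-keto ester it is destroyed by base, and its isolated C2=C3 alkene rules out a final hydrogenolysis. The feature that makes the key step possible is ring C of the middle unit: O1, C2, C3 and C4 form a dihydropyran fused to ring A through C4a and C8a, with C4 also bonded to C8 of the bottom unit. This ring is the formal [4+2] adduct of the o-quinone methide O=C8a–C4a=C4 and a β-acetoxy-3,4-dioxygenated styrene.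

## Retrosynthesis

**Ester and unmasking (39 ⇐ 38 ⇐ 37 ⇐ 28 + 35).** The last operations are removal of fifteen silyl groups with acidic fluoride (39 ⇐ 38) and hydrolysis of a methyl enol ether to the C6 ketone (38 ⇐ 37). The bond cut is the acyl C–O bond at bottom O3, giving the silylated trimer 28 with one free hydroxyl and the eight-carbon acid 35. Acylating a catechin monomer earlier would drag a base-labile ester and two alkenes through lithiation, acid catalysis and hydrogenolysis, so the ester is made late. The forward reaction must join a hindered secondary alcohol to an α-quaternary acid, and everything after it must be non-basic.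

**Acyl fragment (35 ⇐ 33 ⇐ 32 ⇐ 30 ⇐ 29).** The C1–O bond is cut back to an ester enolate, and the ring is traced to methyl 2-methoxybenzoate 29 by Birch reduction. This delivers the ketone already masked as the enol ether and the future C2=C3 alkene in the right place; because C1 is quaternary, that alkene cannot move into conjugation later. The enolate hydroxylation (30 → 32) must set the only reagent-controlled stereocentre of the route.

**Protecting-group exchange (28 ⇐ 27 ⇐ 24 ⇐ 23).** No skeletal bond is cut. Benzyl ethers are needed for the organolithium, Brønsted-acid and Lewis-acid chemistry but cannot be removed once the alkene is present, so they are exchanged for silyl ethers before acylation. Bottom O3 is carried as a benzyl ether and is therefore uncovered together with the phenols in 24. Middle and top O3 are TBS ethers that survive hydrogenolysis; a silyl ether at bottom O3 would be indistinguishable from these after the exchange. The twelve phenols of 24 fall into two classes, and they are silylated in two stages.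
- The six ring-A phenols include the four that flank the interflavan bonds and react slowly. They are silylated first (27 ⇐ 24), while the three catechols are held as cyclic phenylboronic esters, which also keeps these oxidation-prone rings away from base and air during the long reaction.
- The six unhindered catechol phenols follow under mild conditions (28 ⇐ 27).
The forward demand in both stages is that the single secondary alcohol stays free.

**Top interflavan bond (23 ⇐ 17 + 22; 22 ⇐ 21 ⇐ 20 ⇐ 19 ⇐ 18).** The C4(top)–C8(middle) bond is cut to a C4 cation equivalent of epicatechin and the dimer 17 as nucleophile. This is the place for a cationic coupling, because in a 2,3-cis unit the C2 aryl and C3 oxygen both block the α face and 4β selectivity is reliable. A bromine at C8 of 22 prevents self-condensation and chain growth and is lost in the hydrogenolysis. The forward reaction must choose C8 of the middle unit over the two C6 positions.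

**Middle ring C (17 ⇐ 16 ⇐ 15 ⇐ 10 + 13).** After a protecting-group change at middle O3, the O1–C2 and C3–C4 bonds of the middle unit are cut. The neighbouring cut, C4–C8 by cationic coupling of a C4-activated catechin, needs an excess of nucleophile and depends on a participating group for the 3,4-trans result in a 2,3-trans unit. The [4+2] cut instead creates C2, C3 and C4 in one step while the interflavan bond is already in place, so no 4→6 isomer can arise. The precursors are the diaryl carbinol 10 and the achiral enol acetate 13. The forward reaction must control regiochemistry, relative configuration and the face of the methide.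

**Carbinol (10 ⇐ 9 ⇐ 4 + 7; 4 ⇐ 3 ⇐ 2 ⇐ 1; 7 ⇐ 6 ⇐ 5).** The C8–C(carbinol) bond is cut to the 8-lithio derivative of perbenzylated catechin and a salicylaldehyde whose phenol is masked as an allyl ether, removable without acid. Bromination of the catechin ether is C8-selective, so the bottom unit is used intact with both stereocentres. The carbinol configuration is irrelevant because it is ionised in the key step.

**Dienophile (13 ⇐ 12 ⇐ 11).** The enol acetate is traced to the benzylideneacetone 12 by a Baeyer–Villiger cut of the O–C(vinyl) bond, and 12 to 3,4-bis(benzyloxy)benzaldehyde 11 and acetone. This fixes the E geometry, which enolisation of an arylacetaldehyde would not.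

## Roads not taken

**Alternative 1:** The acyl group would be taken from benzoic acid A2 by whole-cell dihydroxylation (Ralstonia eutropha B9, benzoate 1,2-dioxygenase, O2) to (1S,2R)-1,2-dihydroxycyclohexa-3,5-diene-1-carboxylic acid A1. The cut is the two C–O bonds at C1 and C2 of the acyl ring.
- Merit: the quaternary carbinol arrives as a single enantiomer with the correct configuration in one step. In this respect it is better than the chosen plan, whose hydroxylation (step 22) relies on a chiral reagent of uncertain selectivity.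
- Weak points: A1 has two ring alkenes, and only the one next to the secondary carbinol must be saturated. The diol must be protected through esterification. The secondary alcohol must be oxidised after the fragment is on the trimer. A fermentation has to be set up. It also says nothing about the flavan core.
- What the chosen plan sets against it: a four-step chemical route from a commercial ester that delivers the ketone already masked, needs no redox step after coupling, and allows the minor acyl epimer to be removed as a diastereomer after esterification to the enantiopure trimer.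

**Alternative 2:** Ring C of the bottom unit would be closed and the carbinol carbon attached in one flask. Lithium 2,2,6,6-tetramethylpiperidide would convert the fluoroarene A4 into a C8–C8a aryne, the C2 alkoxide would add at C8a, and the resulting C8 aryllithium would add to the aldehyde to give carbinol A3. The cuts are O1–C8a and C8–C(carbinol).
- Merit: two bonds in one operation, and the C8 position is defined by construction and does not depend on a selective bromination. In that respect it is as good as or better than steps 3 and 6.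
- Weak points: it rebuilds a unit that is sold enantiopure. A4 needs its two stereocentres set by asymmetric synthesis and a fluorinated ring A prepared. A3 still has to be ionised and cyclised as in step 10, so nothing is saved downstream. Its O3 methoxymethyl group needs acid for removal.
- What the chosen plan sets against it: three known steps from (+)-catechin to bromide 4.

**Alternative 3:** Ring A of the bottom unit would be grown onto C4 of a finished middle unit by a thermal Danheiser-type benzannulation (vinylketene formation, [2+2] with a siloxyalkyne, 4π opening, 6π closure), giving the 2-(flavan-4-yl)-6-cinnamyl phenol A5. The cuts are C8–C8a, C6–C7 and C4a–C8a of the bottom unit.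
- Merit: the interflavan regiochemistry is fixed by ring construction, and O5, O7 and O1 of the bottom unit come out differentiated. The chosen plan cannot match that differentiation, though it does not need it.
- Weak points: the 4α stereocentre of the middle unit, the hardest one, must already be in place before the annulation. Ring C of the bottom unit must then be built from the cinnamyl phenol by asymmetric dihydroxylation and cyclisation, although catechin contains it. The sequence is heated with an acid- and heat-sensitive benzylic C4 present, and it is clearly longer.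
- What the chosen plan sets against it: the middle C4 centre and ring C are made in the same step, and the bottom unit is used as bought.

Key step: step 10

**Assumptions.**
- The sense of induction of TRIP in step 10 and of the (+)-(2R,8aS)-oxaziridine in step 22 cannot be derived from the structures alone. This antipode of the oxaziridine is written; the mirror-image reagent (both are commercial) would be used if the opposite sense were found. TRIP, also sold in both forms, is defined as the enantiomer that gives 15.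
- 3,4-Bis(benzyloxy)benzaldehyde 11 and methyl 2-methoxybenzoate 29 are treated as commercial.
- Cyclic phenylboronic esters of catechols are taken to persist under TBSCl and a hindered tertiary amine in dry DMF and to be exchanged off by pinacol.

## Steps

Step 1
Reactants: 1 (+)-catechin
Product: 2 5,7,3',4'-tetra-O-benzyl-(+)-catechin
Conditions: BnBr, K2CO3, DMF, 0 °C to rt
Reagents that add atoms: benzyl bromide, BrCc1ccccc1
Why: Williamson ether synthesis; carbonate deprotonates only the four phenols, so the secondary 3-OH stays free and C2/C3 are untouched.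

Step 2
Reactants: 2 5,7,3',4'-tetra-O-benzyl-(+)-catechin
Product: 3 3,5,7,3',4'-penta-O-benzyl-(+)-catechin
Conditions: NaH, BnBr, n-Bu4NI (cat.), DMF, 0 °C to rt
Reagents that add atoms: benzyl bromide, BrCc1ccccc1
Why: Williamson etherification of the secondary alkoxide; with all phenols capped there is no pathway for C2 epimerisation.

Step 3
Reactants: 3 3,5,7,3',4'-penta-O-benzyl-(+)-catechin
Product: 4 8-bromo-3,5,7,3',4'-penta-O-benzyl-(+)-catechin
Conditions: NBS, CH2Cl2, −78 to 0 °C
Reagents that add atoms: N-bromosuccinimide, O=C1CCC(=O)N1Br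
Why: Electrophilic aromatic bromination; in 5,7-dialkoxyflavans C8 reacts ahead of C6, which is flanked by two benzyloxy groups.

Step 4
Reactants: 5 2,4,6-trihydroxybenzaldehyde
Product: 6 4,6-bis(benzyloxy)-2-hydroxybenzaldehyde
Conditions: BnBr (2 equiv), K2CO3, DMF, rt
Reagents that add atoms: benzyl bromide, BrCc1ccccc1
Why: Williamson etherification; after the para and one ortho hydroxyl are alkylated, the remaining ortho hydroxyl is held in a hydrogen bond to the formyl group and is the least nucleophilic.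

Step 5
Reactants: 6 4,6-bis(benzyloxy)-2-hydroxybenzaldehyde
Product: 7 2-(allyloxy)-4,6-bis(benzyloxy)benzaldehyde
Conditions: allyl bromide, K2CO3, DMF, 60 °C
Reagents that add atoms: allyl bromide, C=CCBr
Why: Williamson etherification of the chelated phenol under warmer conditions; the allyl ether can later be removed without acid.

Step 6
Reactants: 4 8-bromo-3,5,7,3',4'-penta-O-benzyl-(+)-catechin; 7 2-(allyloxy)-4,6-bis(benzyloxy)benzaldehyde
Product: 9 [2-(allyloxy)-4,6-bis(benzyloxy)phenyl](3,5,7,3',4'-penta-O-benzylcatechin-8-yl)methanol (both carbinol epimers), via aryllithium 8 (not isolated)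
Conditions: t-BuLi (2.1 equiv), THF, −78 °C; then 7, −78 to −40 °C; H2O
Reagents that add atoms: none
Why: Bromine–lithium exchange (the second equivalent of t-BuLi destroys t-BuBr) followed by 1,2-addition of the aryllithium to the aldehyde; the carbinol centre forms as a mixture of epimers, which does not matter because it is ionised in step 10.

Step 7
Reactants: 9 [2-(allyloxy)-4,6-bis(benzyloxy)phenyl](3,5,7,3',4'-penta-O-benzylcatechin-8-yl)methanol
Product: 10 [4,6-bis(benzyloxy)-2-hydroxyphenyl](3,5,7,3',4'-penta-O-benzylcatechin-8-yl)methanol (both carbinol epimers)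
Conditions: Pd(PPh3)4 (5 mol %), K2CO3, MeOH/THF, rt; base-washed work-up
Reagents that add atoms: none
Why: Tsuji–Trost deallylation; zerovalent palladium ionises the aryl allyl ether and methanol traps the allyl fragment, under basic conditions that do not ionise the very labile diaryl carbinol.

Step 8
Reactants: 11 3,4-bis(benzyloxy)benzaldehyde
Product: 12 (E)-4-[3,4-bis(benzyloxy)phenyl]but-3-en-2-one
Conditions: acetone (excess), aq. NaOH (cat.), EtOH, rt
Reagents that add atoms: acetone, CC(C)=O
Why: Claisen–Schmidt condensation; dehydration of the aldol gives the conjugated E-enone, and excess acetone suppresses double condensation.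

Step 9
Reactants: 12 (E)-4-[3,4-bis(benzyloxy)phenyl]but-3-en-2-one
Product: 13 (E)-2-[3,4-bis(benzyloxy)phenyl]vinyl acetate
Conditions: mCPBA (1.05 equiv), NaHCO3, CH2Cl2, 0 °C to rt
Reagents that add atoms: 3-chloroperbenzoic acid, OOC(=O)c1cccc(Cl)c1
Why: Baeyer–Villiger oxidation; the electron-rich alkenyl group migrates in preference to methyl with retention of the E geometry, giving the enol acetate directly.

Step 10
Reactants: 10 [4,6-bis(benzyloxy)-2-hydroxyphenyl](3,5,7,3',4'-penta-O-benzylcatechin-8-yl)methanol; 13 (E)-2-[3,4-bis(benzyloxy)phenyl]vinyl acetate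
Product: 15 3-O-acetyl-5,7,3',4'-tetra-O-benzylcatechin-(4α→8)-3,5,7,3',4'-penta-O-benzylcatechin, via o-quinone methide 14 (not isolated)
Conditions: TRIP [3,3'-bis(2,4,6-triisopropylphenyl)-1,1'-binaphthyl-2,2'-diyl hydrogen phosphate] (10 mol %, enantiomer giving 4S in the middle unit), 13 (4 equiv), 4 Å MS, CH2Cl2, −20 °C to rt, slow addition of 10
Reagents that add atoms: none
Why: The phosphoric acid protonates the doubly benzylic hydroxyl of 10, water leaves to the sieves, and both carbinol epimers converge on the o-quinone methide 14, which stays hydrogen-bonded to the chiral phosphate through its carbonyl oxygen. The acetoxy-bearing carbon of 13 bonds to the methide carbon (future C4) while positive charge builds at the benzylic carbon, and the methide oxygen then closes O1–C2, so ring C forms as a six-membered ring by a polar, asynchronous inverse-demand oxa-[4+2] addition (4π heterodiene plus 2π alkene). The closest known reaction type is the Brønsted-acid-catalysed [4+2] of o-quinone methides from o-hydroxybenzhydrols with styrenes and enol derivatives. The required regiochemistry (aryl at C2, acetoxy at C3) is secured because the 4-benzyloxyphenyl group is a far stronger cation-stabilising donor than the acetoxy group. The C2/C3 trans relation follows from the E geometry of 13 in a suprafacial addition and is also the all-equatorial outcome if closure is stepwise. C4 trans to C3 and cis to C2 follows from reaction through the E methide, whose bottom-unit aryl group points away from the forming O1–C2 bond (the methide geometries interconvert through the protonated form), combined with an endo-aryl, exo-acetoxy approach of 13. The absolute configuration at C4 (S) is set by the face of the phosphate-bound methide left open by the 3,3'-aryl groups of the catalyst, since the bottom-unit stereocentres are remote. Friedel–Crafts self-condensation at the free C6 and C8 positions is suppressed by adding 10 slowly to an excess of 13 and by the steric shielding of the tetra-ortho-substituted methide.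

Step 11
Reactants: 15 3-O-acetyl-5,7,3',4'-tetra-O-benzylcatechin-(4α→8)-3,5,7,3',4'-penta-O-benzylcatechin
Product: 16 5,7,3',4'-tetra-O-benzylcatechin-(4α→8)-3,5,7,3',4'-penta-O-benzylcatechin (middle 3-OH free)
Conditions: K2CO3 (cat.), MeOH/THF, rt to 40 °C
Reagents that add atoms: none
Why: Methanolysis (transesterification) of the acetate; benzyl ethers and the interflavan bond are stable to base, and acyl–oxygen cleavage leaves C3 untouched.

Step 12
Reactants: 16 5,7,3',4'-tetra-O-benzylcatechin-(4α→8)-3,5,7,3',4'-penta-O-benzylcatechin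
Product: 17 3-O-TBS-5,7,3',4'-tetra-O-benzylcatechin-(4α→8)-3,5,7,3',4'-penta-O-benzylcatechin
Conditions: TBSOTf, 2,6-lutidine, CH2Cl2, 0 °C to rt
Reagents that add atoms: tert-butyldimethylsilyl triflate, CC(C)(C)[Si](C)(C)OS(=O)(=O)C(F)(F)F
Why: Silyl triflate silylation of a hindered secondary alcohol; the silyl ether survives hydrogenolysis and leaves only with fluoride at the end.

Step 13
Reactants: 18 (−)-epicatechin
Product: 19 5,7,3',4'-tetra-O-benzyl-(−)-epicatechin
Conditions: BnBr, K2CO3, DMF, 0 °C to rt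
Reagents that add atoms: benzyl bromide, BrCc1ccccc1
Why: Williamson ether synthesis selective for the phenols, as in step 1.

Step 14
Reactants: 19 5,7,3',4'-tetra-O-benzyl-(−)-epicatechin
Product: 20 8-bromo-5,7,3',4'-tetra-O-benzyl-(−)-epicatechin
Conditions: NBS, CH2Cl2, −78 °C to rt
Reagents that add atoms: N-bromosuccinimide, O=C1CCC(=O)N1Br
Why: C8-selective electrophilic bromination; the bromine caps the only strongly nucleophilic position of the future electrophile.

Step 15
Reactants: 20 8-bromo-5,7,3',4'-tetra-O-benzyl-(−)-epicatechin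
Product: 21 8-bromo-5,7,3',4'-tetra-O-benzyl-4β-(2-ethoxyethoxy)epicatechin
Conditions: DDQ, 2-ethoxyethanol, CH2Cl2, rt
Reagents that add atoms: 2-ethoxyethanol, CCOCCO
Why: Benzylic oxidation by hydride abstraction; the ring-A-stabilised C4 cation is trapped by the alcohol on the β face, anti to the C2 aryl and C3 hydroxyl groups.

Step 16
Reactants: 21 8-bromo-5,7,3',4'-tetra-O-benzyl-4β-(2-ethoxyethoxy)epicatechin
Product: 22 8-bromo-3-O-TBS-5,7,3',4'-tetra-O-benzyl-4β-(2-ethoxyethoxy)epicatechin
Conditions: TBSCl, imidazole, DMF, rt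
Reagents that add atoms: tert-butyldimethylsilyl chloride, CC(C)(C)[Si](C)(C)Cl
Why: Imidazole-mediated silylation; the non-Lewis-acidic conditions leave the acetal-like C4 ether intact.

Step 17
Reactants: 17 3-O-TBS-5,7,3',4'-tetra-O-benzylcatechin-(4α→8)-3,5,7,3',4'-penta-O-benzylcatechin; 22 8-bromo-3-O-TBS-5,7,3',4'-tetra-O-benzyl-4β-(2-ethoxyethoxy)epicatechin
Product: 23 8-bromo-3-O-TBS-5,7,3',4'-tetra-O-benzylepicatechin-(4β→8)-3-O-TBS-5,7,3',4'-tetra-O-benzylcatechin-(4α→8)-3,5,7,3',4'-penta-O-benzylcatechin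
Conditions: Me3SiOTf (0.2 equiv), CH2Cl2, −78 to −40 °C; Et3N quench
Reagents that add atoms: none
Why: Lewis-acid ionisation of the C4 ether and Friedel–Crafts alkylation at C8 of the middle unit, the most nucleophilic free position of 17. Attack anti to the C2 aryl and C3 silyloxy groups (both on the α face) gives the 4β, 3,4-trans bond. The bromine prevents self-condensation and chain growth.

Step 18
Reactants: 23 protected trimer
Product: 24 3-O-TBS-epicatechin-(4β→8)-3-O-TBS-catechin-(4α→8)-catechin (twelve phenols and bottom 3-OH free)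
Conditions: H2 (1 atm), Pd(OH)2/C, Et3N (3 equiv), THF/MeOH, rt
Reagents that add atoms: none
Why: Hydrogenolysis of thirteen benzyl ethers with hydrodebromination at C8 of the top unit; triethylamine takes up HBr so that the secondary silyl ethers and the acid-labile interflavan bonds survive.

Step 19
Reactants: 24 3-O-TBS-epicatechin-(4β→8)-3-O-TBS-catechin-(4α→8)-catechin
Product: 27 ring-A hexa-O-TBS derivative of 24 (5-O- and 7-O-TBS on each unit; three catechols and bottom 3-OH free), via tris(phenylboronate) 25 (not isolated), via silylated tris(phenylboronate) 26 (not isolated)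
Conditions: PhB(OH)2 (3.3 equiv), 4 Å MS, THF, rt; then TBSCl (7 equiv), i-Pr2NEt, DMF, 0 °C to rt; then pinacol (4 equiv), rt
Reagents that add atoms: tert-butyldimethylsilyl chloride, CC(C)(C)[Si](C)(C)Cl
Why: Transient boronic ester protection: phenylboronic acid condenses only with the three catechol (1,2-diphenol) pairs to five-membered cyclic esters, so TBSCl with a hindered amine silylates the six ring-A phenols, and transesterification to the more stable pinacol boronate then frees the catechols. The hindered secondary 3-OH is not silylated by TBSCl in the absence of imidazole, and the masked catechols are shielded from base and air during the slow silylation of the phenols next to the interflavan bonds.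

Step 20
Reactants: 27 ring-A hexa-O-TBS derivative of 24
Product: 28 dodeca-O-TBS (all phenols) 3-O-TBS-epicatechin-(4β→8)-3-O-TBS-catechin-(4α→8)-catechin with free bottom 3-OH
Conditions: TBSCl (7 equiv), imidazole, DMF, 0 °C to rt
Reagents that add atoms: tert-butyldimethylsilyl chloride, CC(C)(C)[Si](C)(C)Cl
Why: Imidazole-mediated silylation of the six unhindered catechol phenols, which react much faster than the hindered secondary C3 hydroxyl, as known for flavan-3-ols; the bottom 3-OH is left as the only free hydroxyl.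

Step 21
Reactants: 29 methyl 2-methoxybenzoate
Product: 30 methyl 2-methoxycyclohexa-2,5-diene-1-carboxylate
Conditions: K, NH3 (l), THF, t-BuOH (1 equiv), −78 °C; then NH4Cl
Reagents that add atoms: none
Why: Birch reduction; electron transfer, protonation para to the ester and kinetic protonation of the ester dienolate at C1 give the 2,5-diene, with the methoxy-bearing alkene kept as an enol ether.

Step 22
Reactants: 30 methyl 2-methoxycyclohexa-2,5-diene-1-carboxylate
Product: 32 methyl (S)-1-hydroxy-2-methoxycyclohexa-2,5-diene-1-carboxylate, via sodium enolate 31 (not isolated)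
Conditions: NaN(SiMe3)2, THF, −78 °C; then (+)-(2R,8aS)-(camphorsulfonyl)oxaziridine, −78 to −40 °C; AcOH
Reagents that add atoms: (+)-(2R,8aS)-(camphorsulfonyl)oxaziridine, O=S1(=O)C[C@@]23CC[C@@H](C2(C)C)C[C@]34ON14
Why: Enolate hydroxylation with an N-sulfonyloxaziridine; the ester enolate attacks the oxaziridine oxygen through C1, the position also alkylated in Birch reduction–alkylations. The camphor skeleton of the reagent differentiates the two enolate faces, which are flanked by a methoxy-substituted and an unsubstituted vinyl carbon, and so sets the S quaternary carbinol.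

Step 23
Reactants: 32 methyl (S)-1-hydroxy-2-methoxycyclohexa-2,5-diene-1-carboxylate
Product: 33 lithium (S)-1-hydroxy-2-methoxycyclohexa-2,5-diene-1-carboxylate
Conditions: LiOH (1.05 equiv), THF/H2O, 0 °C to rt; lyophilise
Reagents that add atoms: lithium hydroxide, [Li+].[OH-]
Why: Saponification assisted by the α-hydroxyl; enol ether and skipped diene are stable to base, and isolation as the lithium salt keeps the enol ether away from a free carboxylic acid.

Step 24
Reactants: 33 lithium (S)-1-hydroxy-2-methoxycyclohexa-2,5-diene-1-carboxylate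
Product: 35 (S)-2-methoxy-1-(triethylsilyloxy)cyclohexa-2,5-diene-1-carboxylic acid, via bis(triethylsilyl) derivative 34 (not isolated)
Conditions: Et3SiOTf (2.5 equiv), 2,6-lutidine, CH2Cl2, 0 °C; then MeOH, K2CO3 (cat.), 0 °C; cold buffered work-up
Reagents that add atoms: triethylsilyl triflate, CC[Si](CC)(CC)OS(=O)(=O)C(F)(F)F
Why: The silyl triflate silylates both the tertiary alcohol and the carboxylate; methanol then cleaves only the labile silyl ester, leaving the tertiary silyl ether that blocks self-acylation in step 25.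

Step 25
Reactants: 28 silylated trimer with free bottom 3-OH; 35 (S)-2-methoxy-1-(triethylsilyloxy)cyclohexa-2,5-diene-1-carboxylic acid
Product: 37 bottom-unit 3-O-[(S)-2-methoxy-1-(triethylsilyloxy)cyclohexa-2,5-diene-1-carbonyl] ester of 28, via mixed anhydride 36 (not isolated)
Conditions: 35 (3 equiv), 2,4,6-trichlorobenzoyl chloride, Et3N, THF, 0 °C to rt; then 28, 4-(dimethylamino)pyridine, toluene, rt to 40 °C
Reagents that add atoms: none
Why: Yamaguchi esterification; the acyl-pyridinium derived from the mixed anhydride acylates the only free hydroxyl under non-acidic conditions that preserve the enol ether. Any minor acyl epimer from step 22 becomes a diastereomer and can be removed by chromatography.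

Step 26
Reactants: 37 bottom-unit dienyl ester
Product: 38 bottom-unit 3-O-[(S)-6-oxo-1-(triethylsilyloxy)cyclohex-2-ene-1-carbonyl] ester of 28
Conditions: aq. oxalic acid (0.5 M), THF, 0 °C to rt
Reagents that add atoms: water, O
Why: Acid-catalysed hydrolysis of the methyl enol ether (C-protonation, hydration, loss of methanol) gives the C6 ketone. The remaining alkene cannot move into conjugation because C1 is quaternary, and aryl and hindered alkyl silyl ethers tolerate the dilute acid.

Step 27
Reactants: 38 fully silylated keto ester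
Product: 39 epicatechin-(4β→8)-catechin-(4α→8)-catechin bottom-unit 3-O-[(S)-1-hydroxy-6-oxocyclohex-2-ene-1-carboxylate] (CNP0159807.2)
Conditions: HF·pyridine, pyridine, THF, 0 °C to rt
Reagents that add atoms: none
Why: Fluoride-mediated cleavage of fourteen TBS ethers and the tertiary TES ether under acidic, non-basic conditions, chosen because the α-hydroxy-β-keto ester does not survive base; no stereocentre is touched.

## Compound list

1 | (+)-catechin | O[C@H]1Cc2c(O)cc(O)cc2O[C@@H]1c1ccc(O)c(O)c1 | starting material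
2 | 5,7,3',4'-tetra-O-benzyl-(+)-catechin | O[C@H]1Cc2c(OCc7ccccc7)cc(OCc7ccccc7)cc2O[C@@H]1c1ccc(OCc7ccccc7)c(OCc7ccccc7)c1 | intermediate
3 | 3,5,7,3',4'-penta-O-benzyl-(+)-catechin | c7ccccc7CO[C@H]1Cc2c(OCc7ccccc7)cc(OCc7ccccc7)cc2O[C@@H]1c1ccc(OCc7ccccc7)c(OCc7ccccc7)c1 | intermediate
4 | 8-bromo-3,5,7,3',4'-penta-O-benzyl-(+)-catechin | c7ccccc7CO[C@H]1Cc2c(OCc7ccccc7)cc(OCc7ccccc7)c(Br)c2O[C@@H]1c1ccc(OCc7ccccc7)c(OCc7ccccc7)c1 | intermediate
5 | 2,4,6-trihydroxybenzaldehyde | O=Cc1c(O)cc(O)cc1O | starting material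
6 | 4,6-bis(benzyloxy)-2-hydroxybenzaldehyde | O=Cc1c(O)cc(OCc2ccccc2)cc1OCc1ccccc1 | intermediate
7 | 2-(allyloxy)-4,6-bis(benzyloxy)benzaldehyde | C=CCOc1cc(OCc2ccccc2)cc(OCc2ccccc2)c1C=O | intermediate
8 | 8-lithio-3,5,7,3',4'-penta-O-benzyl-(+)-catechin (not isolated) | c7ccccc7CO[C@H]1Cc2c(OCc7ccccc7)cc(OCc7ccccc7)c([Li])c2O[C@@H]1c1ccc(OCc7ccccc7)c(OCc7ccccc7)c1 | intermediate
9 | [2-(allyloxy)-4,6-bis(benzyloxy)phenyl](3,5,7,3',4'-penta-O-benzylcatechin-8-yl)methanol, carbinol epimers | c7ccccc7CO[C@H]1Cc2c(OCc7ccccc7)cc(OCc7ccccc7)c(C(O)c3c(OCC=C)cc(OCc7ccccc7)cc3OCc7ccccc7)c2O[C@@H]1c1ccc(OCc7ccccc7)c(OCc7ccccc7)c1 | intermediate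
10 | [4,6-bis(benzyloxy)-2-hydroxyphenyl](3,5,7,3',4'-penta-O-benzylcatechin-8-yl)methanol, carbinol epimers | c7ccccc7CO[C@H]1Cc2c(OCc7ccccc7)cc(OCc7ccccc7)c(C(O)c3c(O)cc(OCc7ccccc7)cc3OCc7ccccc7)c2O[C@@H]1c1ccc(OCc7ccccc7)c(OCc7ccccc7)c1 | intermediate
11 | 3,4-bis(benzyloxy)benzaldehyde | O=Cc1ccc(OCc2ccccc2)c(OCc2ccccc2)c1 | starting material
12 | (E)-4-[3,4-bis(benzyloxy)phenyl]but-3-en-2-one | CC(=O)/C=C/c1ccc(OCc2ccccc2)c(OCc2ccccc2)c1 | intermediate
13 | (E)-2-[3,4-bis(benzyloxy)phenyl]vinyl acetate | CC(=O)O/C=C/c1ccc(OCc2ccccc2)c(OCc2ccccc2)c1 | intermediate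
14 | o-quinone methide, (E)-3,5-bis(benzyloxy)-6-[(3,5,7,3',4'-penta-O-benzylcatechin-8-yl)methylidene]cyclohexa-2,4-dien-1-one (not isolated) | c7ccccc7CO[C@H]1Cc2c(OCc7ccccc7)cc(OCc7ccccc7)c(/C=C3/C(=O)C=C(OCc7ccccc7)C=C3OCc7ccccc7)c2O[C@@H]1c1ccc(OCc7ccccc7)c(OCc7ccccc7)c1 | intermediate
15 | 3-O-acetyl-5,7,3',4'-tetra-O-benzylcatechin-(4α→8)-3,5,7,3',4'-penta-O-benzylcatechin | c7ccccc7CO[C@H]1Cc2c(OCc7ccccc7)cc(OCc7ccccc7)c([C@@H]3c4c(OCc7ccccc7)cc(OCc7ccccc7)cc4O[C@H](c4ccc(OCc7ccccc7)c(OCc7ccccc7)c4)[C@H]3OC(C)=O)c2O[C@@H]1c1ccc(OCc7ccccc7)c(OCc7ccccc7)c1 | intermediate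
16 | 5,7,3',4'-tetra-O-benzylcatechin-(4α→8)-3,5,7,3',4'-penta-O-benzylcatechin | c7ccccc7CO[C@H]1Cc2c(OCc7ccccc7)cc(OCc7ccccc7)c([C@@H]3c4c(OCc7ccccc7)cc(OCc7ccccc7)cc4O[C@H](c4ccc(OCc7ccccc7)c(OCc7ccccc7)c4)[C@H]3O)c2O[C@@H]1c1ccc(OCc7ccccc7)c(OCc7ccccc7)c1 | intermediate
17 | 3-O-TBS-5,7,3',4'-tetra-O-benzylcatechin-(4α→8)-3,5,7,3',4'-penta-O-benzylcatechin | c7ccccc7CO[C@H]1Cc2c(OCc7ccccc7)cc(OCc7ccccc7)c([C@@H]3c4c(OCc7ccccc7)cc(OCc7ccccc7)cc4O[C@H](c4ccc(OCc7ccccc7)c(OCc7ccccc7)c4)[C@H]3O[Si](C)(C)C(C)(C)C)c2O[C@@H]1c1ccc(OCc7ccccc7)c(OCc7ccccc7)c1 | intermediate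
18 | (−)-epicatechin | O[C@@H]1Cc2c(O)cc(O)cc2O[C@@H]1c1ccc(O)c(O)c1 | starting material
19 | 5,7,3',4'-tetra-O-benzyl-(−)-epicatechin | O[C@@H]1Cc2c(OCc7ccccc7)cc(OCc7ccccc7)cc2O[C@@H]1c1ccc(OCc7ccccc7)c(OCc7ccccc7)c1 | intermediate
20 | 8-bromo-5,7,3',4'-tetra-O-benzyl-(−)-epicatechin | O[C@@H]1Cc2c(OCc7ccccc7)cc(OCc7ccccc7)c(Br)c2O[C@@H]1c1ccc(OCc7ccccc7)c(OCc7ccccc7)c1 | intermediate
21 | 8-bromo-5,7,3',4'-tetra-O-benzyl-4β-(2-ethoxyethoxy)epicatechin | CCOCCO[C@H]1c2c(OCc7ccccc7)cc(OCc7ccccc7)c(Br)c2O[C@H](c2ccc(OCc7ccccc7)c(OCc7ccccc7)c2)[C@@H]1O | intermediate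
22 | 8-bromo-3-O-TBS-5,7,3',4'-tetra-O-benzyl-4β-(2-ethoxyethoxy)epicatechin | CCOCCO[C@H]1c2c(OCc7ccccc7)cc(OCc7ccccc7)c(Br)c2O[C@H](c2ccc(OCc7ccccc7)c(OCc7ccccc7)c2)[C@@H]1O[Si](C)(C)C(C)(C)C | intermediate
23 | 8-bromo-3-O-TBS-5,7,3',4'-tetra-O-benzylepicatechin-(4β→8)-3-O-TBS-5,7,3',4'-tetra-O-benzylcatechin-(4α→8)-3,5,7,3',4'-penta-O-benzylcatechin | c7ccccc7CO[C@H]1Cc2c(OCc7ccccc7)cc(OCc7ccccc7)c([C@@H]3c4c(OCc7ccccc7)cc(OCc7ccccc7)c([C@H]5c6c(OCc7ccccc7)cc(OCc7ccccc7)c(Br)c6O[C@H](c6ccc(OCc7ccccc7)c(OCc7ccccc7)c6)[C@@H]5O[Si](C)(C)C(C)(C)C)c4O[C@H](c4ccc(OCc7ccccc7)c(OCc7ccccc7)c4)[C@H]3O[Si](C)(C)C(C)(C)C)c2O[C@@H]1c1ccc(OCc7ccccc7)c(OCc7ccccc7)c1 | intermediate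
24 | 3-O-TBS-epicatechin-(4β→8)-3-O-TBS-catechin-(4α→8)-catechin | O[C@H]1Cc2c(O)cc(O)c([C@@H]3c4c(O)cc(O)c([C@H]5c6c(O)cc(O)cc6O[C@H](c6ccc(O)c(O)c6)[C@@H]5O[Si](C)(C)C(C)(C)C)c4O[C@H](c4ccc(O)c(O)c4)[C@H]3O[Si](C)(C)C(C)(C)C)c2O[C@@H]1c1ccc(O)c(O)c1 | intermediate
25 | tris(phenylboronate) of 24: each ring-B catechol closed as a 2-phenyl-1,3,2-benzodioxaborole (not isolated) | O[C@H]1Cc2c(O)cc(O)c([C@@H]3c4c(O)cc(O)c([C@H]5c6c(O)cc(O)cc6O[C@H](c6ccc7OB(c8ccccc8)Oc7c6)[C@@H]5O[Si](C)(C)C(C)(C)C)c4O[C@H](c4ccc5OB(c6ccccc6)Oc5c4)[C@H]3O[Si](C)(C)C(C)(C)C)c2O[C@@H]1c1ccc2OB(c3ccccc3)Oc2c1 | intermediate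
26 | ring-A hexa-O-TBS tris(phenylboronate) of 24 (not isolated) | O[C@H]1Cc2c(O[Si](C)(C)C(C)(C)C)cc(O[Si](C)(C)C(C)(C)C)c([C@@H]3c4c(O[Si](C)(C)C(C)(C)C)cc(O[Si](C)(C)C(C)(C)C)c([C@H]5c6c(O[Si](C)(C)C(C)(C)C)cc(O[Si](C)(C)C(C)(C)C)cc6O[C@H](c6ccc7OB(c8ccccc8)Oc7c6)[C@@H]5O[Si](C)(C)C(C)(C)C)c4O[C@H](c4ccc5OB(c6ccccc6)Oc5c4)[C@H]3O[Si](C)(C)C(C)(C)C)c2O[C@@H]1c1ccc2OB(c3ccccc3)Oc2c1 | intermediate
27 | ring-A hexa-O-TBS derivative of 24 (5-O- and 7-O-TBS on each unit; catechols and bottom 3-OH free) | O[C@H]1Cc2c(O[Si](C)(C)C(C)(C)C)cc(O[Si](C)(C)C(C)(C)C)c([C@@H]3c4c(O[Si](C)(C)C(C)(C)C)cc(O[Si](C)(C)C(C)(C)C)c([C@H]5c6c(O[Si](C)(C)C(C)(C)C)cc(O[Si](C)(C)C(C)(C)C)cc6O[C@H](c6ccc(O)c(O)c6)[C@@H]5O[Si](C)(C)C(C)(C)C)c4O[C@H](c4ccc(O)c(O)c4)[C@H]3O[Si](C)(C)C(C)(C)C)c2O[C@@H]1c1ccc(O)c(O)c1 | intermediate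
28 | all-phenol dodeca-O-TBS derivative of 24, bottom 3-OH free | O[C@H]1Cc2c(O[Si](C)(C)C(C)(C)C)cc(O[Si](C)(C)C(C)(C)C)c([C@@H]3c4c(O[Si](C)(C)C(C)(C)C)cc(O[Si](C)(C)C(C)(C)C)c([C@H]5c6c(O[Si](C)(C)C(C)(C)C)cc(O[Si](C)(C)C(C)(C)C)cc6O[C@H](c6ccc(O[Si](C)(C)C(C)(C)C)c(O[Si](C)(C)C(C)(C)C)c6)[C@@H]5O[Si](C)(C)C(C)(C)C)c4O[C@H](c4ccc(O[Si](C)(C)C(C)(C)C)c(O[Si](C)(C)C(C)(C)C)c4)[C@H]3O[Si](C)(C)C(C)(C)C)c2O[C@@H]1c1ccc(O[Si](C)(C)C(C)(C)C)c(O[Si](C)(C)C(C)(C)C)c1 | intermediate
29 | methyl 2-methoxybenzoate | COC(=O)c1ccccc1OC | starting material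
30 | methyl 2-methoxycyclohexa-2,5-diene-1-carboxylate | COC(=O)C1C=CCC=C1OC | intermediate
31 | sodium enolate of 30 (not isolated) | COC([O-])=C1C=CCC=C1OC.[Na+] | intermediate
32 | methyl (S)-1-hydroxy-2-methoxycyclohexa-2,5-diene-1-carboxylate | COC1=CCC=C[C@@]1(O)C(=O)OC | intermediate
33 | lithium (S)-1-hydroxy-2-methoxycyclohexa-2,5-diene-1-carboxylate | COC1=CCC=C[C@@]1(O)C(=O)[O-].[Li+] | intermediate
34 | triethylsilyl (S)-2-methoxy-1-(triethylsilyloxy)cyclohexa-2,5-diene-1-carboxylate (not isolated) | COC1=CCC=C[C@@]1(O[Si](CC)(CC)CC)C(=O)O[Si](CC)(CC)CC | intermediate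
35 | (S)-2-methoxy-1-(triethylsilyloxy)cyclohexa-2,5-diene-1-carboxylic acid | COC1=CCC=C[C@@]1(O[Si](CC)(CC)CC)C(=O)O | intermediate
36 | mixed anhydride of 35 with 2,4,6-trichlorobenzoic acid (not isolated) | COC1=CCC=C[C@@]1(O[Si](CC)(CC)CC)C(=O)OC(=O)c1c(Cl)cc(Cl)cc1Cl | intermediate
37 | bottom-unit 3-O-[(S)-2-methoxy-1-(triethylsilyloxy)cyclohexa-2,5-diene-1-carbonyl] ester of 28 | COC1=CCC=C[C@@]1(O[Si](CC)(CC)CC)C(=O)O[C@H]1Cc2c(O[Si](C)(C)C(C)(C)C)cc(O[Si](C)(C)C(C)(C)C)c([C@@H]3c4c(O[Si](C)(C)C(C)(C)C)cc(O[Si](C)(C)C(C)(C)C)c([C@H]5c6c(O[Si](C)(C)C(C)(C)C)cc(O[Si](C)(C)C(C)(C)C)cc6O[C@H](c6ccc(O[Si](C)(C)C(C)(C)C)c(O[Si](C)(C)C(C)(C)C)c6)[C@@H]5O[Si](C)(C)C(C)(C)C)c4O[C@H](c4ccc(O[Si](C)(C)C(C)(C)C)c(O[Si](C)(C)C(C)(C)C)c4)[C@H]3O[Si](C)(C)C(C)(C)C)c2O[C@@H]1c1ccc(O[Si](C)(C)C(C)(C)C)c(O[Si](C)(C)C(C)(C)C)c1 | intermediate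
38 | bottom-unit 3-O-[(S)-6-oxo-1-(triethylsilyloxy)cyclohex-2-ene-1-carbonyl] ester of 28 | O=C1CCC=C[C@@]1(O[Si](CC)(CC)CC)C(=O)O[C@H]1Cc2c(O[Si](C)(C)C(C)(C)C)cc(O[Si](C)(C)C(C)(C)C)c([C@@H]3c4c(O[Si](C)(C)C(C)(C)C)cc(O[Si](C)(C)C(C)(C)C)c([C@H]5c6c(O[Si](C)(C)C(C)(C)C)cc(O[Si](C)(C)C(C)(C)C)cc6O[C@H](c6ccc(O[Si](C)(C)C(C)(C)C)c(O[Si](C)(C)C(C)(C)C)c6)[C@@H]5O[Si](C)(C)C(C)(C)C)c4O[C@H](c4ccc(O[Si](C)(C)C(C)(C)C)c(O[Si](C)(C)C(C)(C)C)c4)[C@H]3O[Si](C)(C)C(C)(C)C)c2O[C@@H]1c1ccc(O[Si](C)(C)C(C)(C)C)c(O[Si](C)(C)C(C)(C)C)c1 | intermediate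
39 | epicatechin-(4β→8)-catechin-(4α→8)-catechin bottom-unit 3-O-[(S)-1-hydroxy-6-oxocyclohex-2-ene-1-carboxylate] (CNP0159807.2) | O=C1CCC=C[C@@]1(O)C(=O)O[C@H]1Cc2c(O)cc(O)c([C@@H]3c4c(O)cc(O)c([C@H]5c6c(O)cc(O)cc6O[C@H](c6ccc(O)c(O)c6)[C@@H]5O)c4O[C@H](c4ccc(O)c(O)c4)[C@H]3O)c2O[C@@H]1c1ccc(O)c(O)c1 | target

## Step count and least certain steps

Total: 27 steps. Longest linear sequence: 15 steps from (+)-catechin (steps 1, 2, 3, 6, 7, 10, 11, 12, 17, 18, 19, 20, 25, 26, 27). The branches are two steps each to 7 and 13, four steps to 22 and four steps to 35.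

**Step 10 (key step).** The most likely failures are poor facial selectivity at the methide (the dienophile has no hydrogen-bond donor for the phosphate, so induction rests on shielding alone) and diversion of the methide into Friedel–Crafts oligomerisation or into the other regiochemistry. A more acidic N-triflylphosphoramide on the same binaphthyl scaffold (the enantiomer that delivers 15) is the first adjustment. The fallback abandons the cycloaddition and sets out from 2:
- DDQ oxidation in the presence of 2-ethoxyethanol gives 5,7,3',4'-tetra-O-benzyl-4β-(2-ethoxyethoxy)catechin F1.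
- Acetylation (Ac2O, pyridine, 4-(dimethylamino)pyridine) gives its 3-O-acetate F2.
- Me3SiOTf-promoted Friedel–Crafts coupling of F2 with an excess of 3 at −78 °C, in which the 3-acetoxy group bridges the β face of the C4 cation and directs the nucleophile to the α face, returns to the route at 15.

**Step 19.** The boronic ester mask may be lost during the long silylation, through exchange with amine hydrochloride or traces of water, so that catechol oxygens are silylated in part and the staging breaks down; the hindered ring-A phenols next to the interflavan bonds may also react incompletely. The fallback replaces the mask by an ester at the one alcohol, sets out from 24 and bypasses step 20 as well: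
- Exhaustive acetylation (Ac2O, pyridine) gives the tridecaacetate F6.
- Hydrazine hydrate in THF/MeOH at 0 °C removes the twelve aryl acetates only, giving the bottom-unit 3-O-acetate with free phenols F7.
- TBSCl/imidazole gives the dodeca-O-TBS 3-O-acetate F8.
- Reduction of the alkyl acetate with i-Bu2AlH at −78 °C returns at 28.

**Step 25.** Acyl transfer between an α-quaternary silyloxy acid and a hindered secondary alcohol may be too slow. The activated acid may also decompose by loss of the silyloxy group with aromatisation. The fallback sets out from 30 and 28: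
- Saponification of 30 and buffered acidification give 2-methoxycyclohexa-2,5-diene-1-carboxylic acid F3.
- This unhindered acid is esterified with 28 under Steglich conditions (DCC, 4-(dimethylamino)pyridine) to the bottom-unit 3-O-(2-methoxycyclohexa-2,5-diene-1-carbonyl) ester F4.
- Deprotonation with KN(SiMe3)2 at −78 °C and oxidation with the same camphorsulfonyl oxaziridine give the bottom-unit 3-O-[(S)-1-hydroxy-2-methoxycyclohexa-2,5-diene-1-carbonyl] ester F5.
- Et3SiOTf/2,6-lutidine returns to the route at 37.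

**Step 22.** The reagent may discriminate poorly between the two faces of an enolate whose flanking carbons differ only by a methoxy group. The fallback sets out from 30:
- Hydroxylation of the sodium enolate with racemic 3-phenyl-2-(phenylsulfonyl)oxaziridine gives racemic methyl 1-hydroxy-2-methoxycyclohexa-2,5-diene-1-carboxylate F9.
- Saponification and cold buffered acidification give the racemic acid F10.
- Fractional crystallisation with 1-phenylethylamine of the appropriate handedness should give the 1-phenylethylammonium salt of the S acid F11.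
- One equivalent of LiOH liberates the amine and returns to the route at 33.

**Step 9.** The peracid may go on to epoxidise the electron-rich enol acetate it has just formed. The fallback sets out from 11:
- Wittig reaction with the ylide from (methoxymethyl)triphenylphosphonium chloride and KOt-Bu gives 1,2-bis(benzyloxy)-4-(2-methoxyvinyl)benzene F12.
- Mild acid hydrolysis gives [3,4-bis(benzyloxy)phenyl]acetaldehyde F13.
- Enol acetylation (Ac2O, KOAc, heat) with separation of the E isomer returns at 13.

## Further compounds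

F1 | step 10 | 5,7,3',4'-tetra-O-benzyl-4β-(2-ethoxyethoxy)catechin | CCOCCO[C@H]1c2c(OCc7ccccc7)cc(OCc7ccccc7)cc2O[C@H](c2ccc(OCc7ccccc7)c(OCc7ccccc7)c2)[C@H]1O
F2 | step 10 | 3-O-acetyl-5,7,3',4'-tetra-O-benzyl-4β-(2-ethoxyethoxy)catechin | CCOCCO[C@H]1c2c(OCc7ccccc7)cc(OCc7ccccc7)cc2O[C@H](c2ccc(OCc7ccccc7)c(OCc7ccccc7)c2)[C@H]1OC(C)=O
F3 | step 25 | 2-methoxycyclohexa-2,5-diene-1-carboxylic acid | COC1=CCC=CC1C(=O)O
F4 | step 25 | bottom-unit 3-O-(2-methoxycyclohexa-2,5-diene-1-carbonyl) ester of 28 (acyl C1 epimers) | COC1=CCC=CC1C(=O)O[C@H]1Cc2c(O[Si](C)(C)C(C)(C)C)cc(O[Si](C)(C)C(C)(C)C)c([C@@H]3c4c(O[Si](C)(C)C(C)(C)C)cc(O[Si](C)(C)C(C)(C)C)c([C@H]5c6c(O[Si](C)(C)C(C)(C)C)cc(O[Si](C)(C)C(C)(C)C)cc6O[C@H](c6ccc(O[Si](C)(C)C(C)(C)C)c(O[Si](C)(C)C(C)(C)C)c6)[C@@H]5O[Si](C)(C)C(C)(C)C)c4O[C@H](c4ccc(O[Si](C)(C)C(C)(C)C)c(O[Si](C)(C)C(C)(C)C)c4)[C@H]3O[Si](C)(C)C(C)(C)C)c2O[C@@H]1c1ccc(O[Si](C)(C)C(C)(C)C)c(O[Si](C)(C)C(C)(C)C)c1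
F5 | step 25 | bottom-unit 3-O-[(S)-1-hydroxy-2-methoxycyclohexa-2,5-diene-1-carbonyl] ester of 28 | COC1=CCC=C[C@@]1(O)C(=O)O[C@H]1Cc2c(O[Si](C)(C)C(C)(C)C)cc(O[Si](C)(C)C(C)(C)C)c([C@@H]3c4c(O[Si](C)(C)C(C)(C)C)cc(O[Si](C)(C)C(C)(C)C)c([C@H]5c6c(O[Si](C)(C)C(C)(C)C)cc(O[Si](C)(C)C(C)(C)C)cc6O[C@H](c6ccc(O[Si](C)(C)C(C)(C)C)c(O[Si](C)(C)C(C)(C)C)c6)[C@@H]5O[Si](C)(C)C(C)(C)C)c4O[C@H](c4ccc(O[Si](C)(C)C(C)(C)C)c(O[Si](C)(C)C(C)(C)C)c4)[C@H]3O[Si](C)(C)C(C)(C)C)c2O[C@@H]1c1ccc(O[Si](C)(C)C(C)(C)C)c(O[Si](C)(C)C(C)(C)C)c1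
F6 | step 19 | tridecaacetate of 24 (twelve aryl acetates and bottom 3-O-acetate) | CC(=O)O[C@H]1Cc2c(OC(C)=O)cc(OC(C)=O)c([C@@H]3c4c(OC(C)=O)cc(OC(C)=O)c([C@H]5c6c(OC(C)=O)cc(OC(C)=O)cc6O[C@H](c6ccc(OC(C)=O)c(OC(C)=O)c6)[C@@H]5O[Si](C)(C)C(C)(C)C)c4O[C@H](c4ccc(OC(C)=O)c(OC(C)=O)c4)[C@H]3O[Si](C)(C)C(C)(C)C)c2O[C@@H]1c1ccc(OC(C)=O)c(OC(C)=O)c1
F7 | step 19 | bottom-unit 3-O-acetate of 24 with free phenols | CC(=O)O[C@H]1Cc2c(O)cc(O)c([C@@H]3c4c(O)cc(O)c([C@H]5c6c(O)cc(O)cc6O[C@H](c6ccc(O)c(O)c6)[C@@H]5O[Si](C)(C)C(C)(C)C)c4O[C@H](c4ccc(O)c(O)c4)[C@H]3O[Si](C)(C)C(C)(C)C)c2O[C@@H]1c1ccc(O)c(O)c1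
F8 | step 19 | bottom-unit 3-O-acetate of 28 | CC(=O)O[C@H]1Cc2c(O[Si](C)(C)C(C)(C)C)cc(O[Si](C)(C)C(C)(C)C)c([C@@H]3c4c(O[Si](C)(C)C(C)(C)C)cc(O[Si](C)(C)C(C)(C)C)c([C@H]5c6c(O[Si](C)(C)C(C)(C)C)cc(O[Si](C)(C)C(C)(C)C)cc6O[C@H](c6ccc(O[Si](C)(C)C(C)(C)C)c(O[Si](C)(C)C(C)(C)C)c6)[C@@H]5O[Si](C)(C)C(C)(C)C)c4O[C@H](c4ccc(O[Si](C)(C)C(C)(C)C)c(O[Si](C)(C)C(C)(C)C)c4)[C@H]3O[Si](C)(C)C(C)(C)C)c2O[C@@H]1c1ccc(O[Si](C)(C)C(C)(C)C)c(O[Si](C)(C)C(C)(C)C)c1
F9 | step 22 | racemic methyl 1-hydroxy-2-methoxycyclohexa-2,5-diene-1-carboxylate | COC1=CCC=CC1(O)C(=O)OC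
F10 | step 22 | racemic 1-hydroxy-2-methoxycyclohexa-2,5-diene-1-carboxylic acid | COC1=CCC=CC1(O)C(=O)O
F11 | step 22 | 1-phenylethylammonium (S)-1-hydroxy-2-methoxycyclohexa-2,5-diene-1-carboxylate (the structure does not show the hand of the enantiopure amine) | COC1=CCC=C[C@@]1(O)C(=O)[O-].CC([NH3+])c1ccccc1
F12 | step 9 | 1,2-bis(benzyloxy)-4-(2-methoxyvinyl)benzene (E/Z) | COC=Cc1ccc(OCc2ccccc2)c(OCc2ccccc2)c1
F13 | step 9 | [3,4-bis(benzyloxy)phenyl]acetaldehyde | O=CCc1ccc(OCc2ccccc2)c(OCc2ccccc2)c1
A1 | alternative 1 | (1S,2R)-1,2-dihydroxycyclohexa-3,5-diene-1-carboxylic acid | O[C@@H]1C=CC=C[C@@]1(O)C(=O)O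
A2 | alternative 1 | benzoic acid | OC(=O)c1ccccc1
A3 | alternative 2 | bottom catechin unit (3-O-methoxymethyl, benzylated) bearing the [2-(allyloxy)-4,6-bis(benzyloxy)phenyl]hydroxymethyl group at C8 | COCO[C@H]1Cc2c(OCc3ccccc3)cc(OCc3ccccc3)c(C(O)c3c(OCC=C)cc(OCc4ccccc4)cc3OCc3ccccc3)c2O[C@@H]1c1ccc(OCc2ccccc2)c(OCc2ccccc2)c1
A4 | alternative 2 | (1R,2S)-1-[3,4-bis(benzyloxy)phenyl]-3-[2,4-bis(benzyloxy)-6-fluorophenyl]-2-(methoxymethoxy)propan-1-ol | COCO[C@H]([C@H](O)c1ccc(OCc2ccccc2)c(OCc2ccccc2)c1)Cc1c(F)cc(OCc2ccccc2)cc1OCc1ccccc1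
A5 | alternative 3 | 2-(benzylated 3-O-benzylcatechin-4α-yl)-6-cinnamyl phenol with O5 benzyl, O7 triisopropylsilyl and free O1 | Oc1c(C/C=C/c2ccc(OCc3ccccc3)c(OCc3ccccc3)c2)c(OCc2ccccc2)cc(O[Si](C(C)C)(C(C)C)C(C)C)c1[C@@H]1c2c(OCc3ccccc3)cc(OCc3ccccc3)cc2O[C@H](c2ccc(OCc3ccccc3)c(OCc3ccccc3)c2)[C@H]1OCc1ccccc1
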